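Compare the two ways out of catalyst intermediate A: it falls back at 0.812 s⁻¹ and goes on to target at 7.3 s⁻¹, faster, so its balance with free catalyst is a kinetic one, not the equilibrium of step 1.

starting material 2.0 mM; second substrate 1.00 mM; protic impurity 0.400 mM; precatalyst 20 µM

    starting material + free catalyst ⇌ catalyst intermediate A (K1 = 16000 M⁻¹, k1 = 13000 M⁻¹ s⁻¹)
    catalyst intermediate A → free catalyst + target (k2 = 7.3 s⁻¹)
    catalyst intermediate B → free catalyst + second product (k3 = 11 s⁻¹)
    precatalyst → free catalyst (k4 = 0.12 s⁻¹)
    second substrate + free catalyst ⇌ catalyst intermediate B (K5 = 720 M⁻¹, k5 = 1.9 × 10⁵ M⁻¹ s⁻¹)
    second substrate + protic impurity → quenched substrate (k6 = 360 M⁻¹ s⁻¹)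

1. the form that holds most of the catalyst when 30 % of the starting material are converted (catalyst intermediate B / free catalyst / catalyst intermediate A / precatalyst)
2. its share of the catalyst then
3. factor on the rate of making target when 30 % of the starting material are converted if precatalyst is charged twice over
4. factor on the rate when 30 % of the starting material are converted if precatalyst is charged at 2.0 µM instead

The round turns far faster than precatalyst opens, so divide the rate of forming intermediate A by the rate of its leaving, and time drops out. Intermediate A per free catalyst is then the fraction of starting material left over the half-load fraction, 0.312: the fraction of the charge at which the two forms are equal, the Michaelis constant over the charge.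

First ask how the working catalyst divides. With 30 % converted, the ratio for intermediate A is 2.24. Protic impurity lasts about 4.63 s, shorter than the 8.33 s that precatalyst takes to open, so count second substrate as its charge less the impurity. Its own half-load fraction, 1.45, then gives intermediate B a ratio of 0.415. Intermediate A therefore holds 61.3 % of the working catalyst.

Next ask how much catalyst works. At that split, with the whole charge active, the conversion takes 6.70 s. Activation adds a lag of up to 8.33 s, and one substitution leaves 80.6 % activated. So the resting state is catalyst intermediate A, with 49.4 %.

Last, change the charge. Hold the split fixed at the same fractions left; the rate then follows charge times activated share. Scale the time inversely with the charge: doubling leaves 68.5 % activated, a factor of 1.70. At 2.0 µM, >99.9 % is activated, a factor of 0.124.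

The forecast named catalyst intermediate A at 49 % with factors 1.6 and 0.13, its doubling factor lower than mine, and held that “Doubling the charge gives less than twice the rate because that conversion is reached sooner”.

The flask gives catalyst intermediate A at 49.0 %, with factors 1.61 and 0.128. There, intermediate A over free catalyst reads 2.24. Use the half-load fraction later in this flask: at 20.0 s, with 43 % of the starting material left, it gives 1.39, and the flask reads 1.40. In the 2.0 µM flask, intermediate B holds 9.18 % at the same conversion. Divide the remaining activated catalyst by 2.24 to one: intermediate A holds 62.8 %, which puts the rate at 0.128 of the 20 µM flask's.

The constants used here were chosen freely.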